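**Plan**
Cuts, in retrosynthetic order: C1=C10 (ring-closing metathesis); C13–Cl and C11–O (chloride opening of an 11,13-epoxide made from the 11(13)-methylene lactone); C12–C11, with C12 excised as CO (the lactone ring); C6–C7 (enal C1–C6 plus ethynyloxirane C7–C11/C13).
Enabling feature: in the butanolide ring (O6, C6, C7, C11, C12) the carbonyl C12 is the only atom outside the carbon chain, and O6 and C11 stand 1,3 across C7. A C6-hydroxyl/C7-ethynyl pair (a but-3-yn-1-ol unit) can therefore take up one CO on O6 and close the ring by bonding C12 to C11.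
Forward: two five-step fragments are joined at C6–C7. An oxidation/Evans–Tishchenko relay sets C6 and puts the acetate on O8. The lactone ring is closed first (CO insertion), its exocyclic alkene becomes the chlorohydrin, and the ten-membered ring is closed last.
The new lactone does three more jobs. It makes C11=C13 the only electron-poor alkene among five, its C7 side chain shields one face of C11, and as a trans-disubstituted five-membered ring it serves as a turn element for the macrocyclisation.
Stereochemistry: C8 and C7 come from a Sharpless epoxide (C7 by inversion in the fragment union), and C2 from a catalytic enantioselective vinylogous Mukaiyama aldol. C6 is set by 1,3-anti hydride delivery from O8, and C11 by attack anti to the C8 chain. The 4E alkene comes from the aldol, and 1(10)Z from ring strain in the metathesis.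

Key step: step 14

Remark: germacrane numbering is used throughout, also for open-chain precursors: C1=C10(C14H3), C2(OH), C3H2, C4(C15H3)=C5, C6(O-lactone), C7, C8(OAc), C9H2; side chain C11(OH), C12(=O), C13H2Cl.

Step 1
Reactants: 1 prop-2-yn-1-ol; 2 3-bromo-2-methylprop-1-ene
Product: 3 5-methylhex-5-en-2-yn-1-ol
Conditions: CuI (10 mol %), K2CO3, n-Bu4NBr (10 mol %), DMF, rt
Reagents that add atoms: none
Why: Copper-catalysed allylation of a terminal alkyne: the copper acetylide of 1 displaces the primary allylic bromide of 2, and the free hydroxyl needs no protection under carbonate base.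

Step 2
Reactants: 3 5-methylhex-5-en-2-yn-1-ol
Product: 4 (2Z)-5-methylhexa-2,5-dien-1-ol
Conditions: H2 (1 atm), Pd/CaCO3 poisoned with Pb(OAc)2, quinoline, EtOAc, rt
Reagents that add atoms: none
Why: Semihydrogenation over poisoned palladium adds H2 syn to the alkyne and should stop at the Z-allylic alcohol, because the isolated 1,1-disubstituted alkene is reduced far more slowly.

Step 3
Reactants: 4 (2Z)-5-methylhexa-2,5-dien-1-ol
Product: 5 [(2S,3R)-3-(2-methylprop-2-enyl)oxiran-2-yl]methanol
Conditions: Ti(Oi-Pr)4 (10 mol %), L-(+)-diethyl tartrate (12 mol %), t-BuOOH, 4 Å molecular sieves, CH2Cl2, −20 °C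
Reagents that add atoms: tert-butyl hydroperoxide, CC(C)(C)OO
Why: Sharpless asymmetric epoxidation: only the alkene next to the titanium-bound hydroxyl is oxidised, and the L-(+)-tartrate ligand delivers oxygen to the face that gives the (2S,3R)-cis-epoxide, which fixes C8 for good and makes C7 a stereodefined leaving-group centre.

Step 4
Reactants: 5 [(2S,3R)-3-(2-methylprop-2-enyl)oxiran-2-yl]methanol
Product: 6 (2R,3R)-3-(2-methylprop-2-enyl)oxirane-2-carbaldehyde
Conditions: TEMPO (10 mol %), PhI(OAc)2, CH2Cl2, 0 °C to rt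
Reagents that add atoms: none
Why: Oxoammonium-mediated (TEMPO) oxidation of the primary alcohol stops at the aldehyde under non-basic conditions, so the oxirane carbon next to the carbonyl is not epimerised.

Step 5
Reactants: 6 (2R,3R)-3-(2-methylprop-2-enyl)oxirane-2-carbaldehyde
Product: 7 (2S,3R)-2-ethynyl-3-(2-methylprop-2-enyl)oxirane
Conditions: dimethyl (1-diazo-2-oxopropyl)phosphonate, K2CO3, MeOH, 0 °C to rt
Reagents that add atoms: dimethyl (1-diazo-2-oxopropyl)phosphonate, COP(=O)(OC)C(=[N+]=[N-])C(C)=O
Why: The Ohira–Bestmann variant of the Seyferth–Gilbert homologation converts the aldehyde into the terminal alkyne (C11≡C13) under carbonate/methanol conditions that epoxy aldehydes tolerate.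

Step 6
Reactants: 8 ethyl 3-methylbut-2-enoate
Product: 10 tert-butyl[(1-ethoxy-3-methylbuta-1,3-dienyl)oxy]dimethylsilane, via lithium dienolate 9 (not isolated)
Conditions: LDA, THF, −78 °C; then TBSCl, DMPU, −78 °C to rt
Reagents that add atoms: tert-butyldimethylsilyl chloride, CC(C)(C)[Si](C)(C)Cl
Why: Kinetic γ-deprotonation to the extended enolate 9 followed by O-silylation is the standard preparation of a silyl dienol ether (silyl ketene acetal) for vinylogous aldol chemistry, and its ketene acetal geometry is of no consequence.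

Step 7
Reactants: 10 tert-butyl[(1-ethoxy-3-methylbuta-1,3-dienyl)oxy]dimethylsilane; 11 acrolein
Product: 13 ethyl (2E,5S)-5-hydroxy-3-methylhepta-2,6-dienoate, via trichlorosilyl ether 12 (not isolated)
Conditions: SiCl4 (1.1 equiv), chiral binaphthyl-2,2′-diamine-derived bisphosphoramide (5 mol %, the enantiomer that opens the Si face), i-Pr2NEt (10 mol %), CH2Cl2, −78 °C; aqueous work-up
Reagents that add atoms: none
Why: Catalytic enantioselective vinylogous Mukaiyama aldol reaction (Lewis-base activation of SiCl4): the chiral phosphoramide-bound silicon cation binds acrolein, the dienol ether attacks through its γ-carbon on the Si face to set C2 as S, and the extended diene geometry should give the 4E alkene.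

Step 8
Reactants: 13 ethyl (2E,5S)-5-hydroxy-3-methylhepta-2,6-dienoate
Product: 14 ethyl (2E,5S)-3-methyl-5-(triethylsilyloxy)hepta-2,6-dienoate
Conditions: TESCl, imidazole, CH2Cl2, 0 °C
Reagents that add atoms: chlorotriethylsilane, CC[Si](Cl)(CC)CC
Why: Standard silylation of the secondary allylic alcohol; the triethylsilyl group is chosen because it should survive steps 9 to 15 and fall off in the acid of step 16.

Step 9
Reactants: 14 ethyl (2E,5S)-3-methyl-5-(triethylsilyloxy)hepta-2,6-dienoate
Product: 15 (2E,5S)-3-methyl-5-(triethylsilyloxy)hepta-2,6-dien-1-ol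
Conditions: i-Bu2AlH (2.2 equiv), CH2Cl2, −78 °C; aq. potassium sodium tartrate
Reagents that add atoms: none
Why: Hydride reduction of the conjugated ester with two equivalents of i-Bu2AlH gives the allylic alcohol by 1,2-reduction without touching the alkenes or the silyl ether.

Step 10
Reactants: 15 (2E,5S)-3-methyl-5-(triethylsilyloxy)hepta-2,6-dien-1-ol
Product: 16 (2E,5S)-3-methyl-5-(triethylsilyloxy)hepta-2,6-dienal
Conditions: MnO2, CH2Cl2, rt
Reagents that add atoms: none
Why: Manganese dioxide oxidation is selective for allylic alcohols and should give the E-enal without over-oxidation or E/Z isomerisation.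

Step 11
Reactants: 7 (2S,3R)-2-ethynyl-3-(2-methylprop-2-enyl)oxirane; 16 (2E,5S)-3-methyl-5-(triethylsilyloxy)hepta-2,6-dienal
Product: 18 (3S,5E,7R,8R,9R)-8-ethynyl-5,11-dimethyl-3-(triethylsilyloxy)dodeca-1,5,11-triene-7,9-diol, via allenylindium alkoxide 17 (not isolated)
Conditions: InI (1.6 equiv), PdCl2(dppf) (5 mol %), THF–HMPA 4:1, rt
Reagents that add atoms: none
Why: Palladium/indium iodide umpolung of a propargylic electrophile (Barbier-type propargylation): zerovalent palladium opens the propargylic C7–O bond in an anti SN2′ sense, InI takes over the allenyl ligand with retention (17), and a closed six-membered SE2′ transition state forges C6–C7 on the indium-bearing face, so that C7 forms with net inversion while C8 is untouched, and the anti-selectivity at C6 (6R drawn) is not critical because C6 is reset in steps 12 and 13.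

Step 12
Reactants: 18 (3S,5E,7R,8R,9R)-8-ethynyl-5,11-dimethyl-3-(triethylsilyloxy)dodeca-1,5,11-triene-7,9-diol
Product: 19 (3S,5E,8R,9R)-8-ethynyl-9-hydroxy-5,11-dimethyl-3-(triethylsilyloxy)dodeca-1,5,11-trien-7-one
Conditions: MnO2, CH2Cl2, rt
Reagents that add atoms: none
Why: Chemoselective manganese dioxide oxidation: only O6–H is allylic, so C8–OH survives and both C6 epimers of 18 converge on one β-hydroxy enone under neutral conditions that spare the acidic C7–H.

Step 13
Reactants: 19 (3S,5E,8R,9R)-8-ethynyl-9-hydroxy-5,11-dimethyl-3-(triethylsilyloxy)dodeca-1,5,11-trien-7-one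
Product: 21 (3S,5E,7R,8S,9R)-8-ethynyl-7-hydroxy-5,11-dimethyl-3-(triethylsilyloxy)dodeca-1,5,11-trien-9-yl acetate, via acetaldehyde hemiacetal 20 (not isolated)
Conditions: SmI2 (30 mol %), CH3CHO (10 equiv), THF, −10 °C
Reagents that add atoms: acetaldehyde, CC=O
Why: Evans–Tishchenko reduction: trivalent samarium ties hemiacetal 20 to the ketone in a chair-like six-membered array and the hemiacetal hydride is delivered intramolecularly, which sets C6 1,3-anti to C8 (6R), turns acetaldehyde into the O8 acetate of the target and leaves O6–H as the only free hydroxyl.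

Step 14
Reactants: 21 (3S,5E,7R,8S,9R)-8-ethynyl-7-hydroxy-5,11-dimethyl-3-(triethylsilyloxy)dodeca-1,5,11-trien-9-yl acetate
Product: 24 (1R)-1-[(2R,3R)-2-[(1E,4S)-2-methyl-4-(triethylsilyloxy)hexa-1,5-dienyl]-4-methylene-5-oxotetrahydrofuran-3-yl]-3-methylbut-3-enyl acetate, via alkoxycarbonylpalladium chloride 22 (not isolated), via alkenylpalladium lactone 23 (not isolated)
Conditions: CO (7 atm), PdCl2 (5 mol %), PPh3 (10 mol %), SnCl2 (5 mol %), MeCN, 65 °C
Reagents that add atoms: carbon monoxide, [C-]#[O+]
Why: Divalent palladium, CO and the only free hydroxyl (O6–H) form alkoxycarbonylpalladium chloride 22; its Pd–C12 bond then adds syn across the tethered C11≡C13 triple bond, so the C12–C11 bond is made in the ring-closing event and palladium ends on C13 (23), and protonolysis of the C13–Pd bond by the HCl released in the first stage gives 24 and returns PdCl2. The closest known reaction type is the palladium-catalysed cyclocarbonylation of but-3-yn-1-ols to α-methylene-γ-butyrolactones. The butanolide ring closes in the 5-exo-dig mode, because a syn insertion in the endo sense would have to place palladium trans to C12 on a cis ring alkene, which is geometrically impossible in a six-membered ring. No new stereocentre arises: C6 and C7 are spectators and their relative configuration from steps 11 and 13 becomes the trans ring fusion (H6/H7 anti). The step needs site selectivity between O6 and O8, secured by the Evans–Tishchenko acetate on O8; regioselectivity for C11 over C13, secured by the three-atom tether O6–C6–C7; and chemoselectivity for the alkyne over four alkenes, secured by intramolecular delivery and the stronger binding of alkynes to palladium. One CO thus supplies the last skeletal carbon, and the product carries the only electron-poor alkene of the molecule, which steps 15 and 16 exploit.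

Step 15
Reactants: 24 (1R)-1-[(2R,3R)-2-[(1E,4S)-2-methyl-4-(triethylsilyloxy)hexa-1,5-dienyl]-4-methylene-5-oxotetrahydrofuran-3-yl]-3-methylbut-3-enyl acetate
Product: 26 (1R)-1-[(3R,6R,7R)-6-[(1E,4S)-2-methyl-4-(triethylsilyloxy)hexa-1,5-dienyl]-4-oxo-1,5-dioxaspiro[2.4]heptan-7-yl]-3-methylbut-3-enyl acetate, via peroxy enolate 25 (not isolated)
Conditions: t-BuOOH (3 equiv), n-BuLi (1.5 equiv), THF, −78 to −20 °C
Reagents that add atoms: tert-butyl hydroperoxide, CC(C)(C)OO
Why: Weitz–Scheffer-type nucleophilic epoxidation: the peroxide anion adds only to the electron-poor C13 terminus (the four electron-rich alkenes are inert to a nucleophilic oxidant), and enolate 25 closes onto the O–O bond from the lactone face anti to the C8 side chain on C7, which places the C11–O bond cis to H7.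

Step 16
Reactants: 26 (1R)-1-[(3R,6R,7R)-6-[(1E,4S)-2-methyl-4-(triethylsilyloxy)hexa-1,5-dienyl]-4-oxo-1,5-dioxaspiro[2.4]heptan-7-yl]-3-methylbut-3-enyl acetate
Product: 28 (1R)-1-[(2R,3R,4S)-4-(chloromethyl)-4-hydroxy-2-[(1E,4S)-4-hydroxy-2-methylhexa-1,5-dienyl]-5-oxotetrahydrofuran-3-yl]-3-methylbut-3-enyl acetate, via chlorohydrin triethylsilyl ether 27 (not isolated)
Conditions: HCl (1 M in Et2O, 1.2 equiv), THF, −20 °C; then 1 M aq. HCl, 0 °C
Reagents that add atoms: hydrogen chloride, Cl
Why: Acid-promoted SN2 opening of the spiro-epoxide by chloride occurs at the primary C13 (the C11–O bond is untouched, so C11 keeps its configuration), and the aqueous acid then hydrolyses the triethylsilyl ether while acetate and lactone persist.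

Step 17
Reactants: 28 (1R)-1-[(2R,3R,4S)-4-(chloromethyl)-4-hydroxy-2-[(1E,4S)-4-hydroxy-2-methylhexa-1,5-dienyl]-5-oxotetrahydrofuran-3-yl]-3-methylbut-3-enyl acetate
Product: 29 (1(10)Z,4E,2S,6R,7R,8R,11S)-8-acetoxy-13-chloro-2,11-dihydroxygermacra-1(10),4-dien-6,12-olide
Conditions: second-generation Hoveyda–Grubbs catalyst RuCl2(H2IMes)(=CH-C6H4-2-Oi-Pr) (15 mol %), 1,4-benzoquinone (30 mol %), CH2Cl2 (0.5 mM), 40 °C
Reagents that add atoms: none
Why: Ring-closing metathesis: ruthenium loads on the monosubstituted C1 vinyl group (helped by the free allylic hydroxyl) and closes onto the isopropenyl group with loss of ethene, the trans-lactone and the 4E alkene act as turn elements, and a ten-membered ring that already holds one E alkene should accept the new trisubstituted alkene only as Z.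

**Compound list**
1 | prop-2-yn-1-ol | C#CCO | starting material
2 | 3-bromo-2-methylprop-1-ene | C=C(C)CBr | starting material
3 | 5-methylhex-5-en-2-yn-1-ol | OCC#CCC(C)=C | intermediate
4 | (2Z)-5-methylhexa-2,5-dien-1-ol | OC/C=C\CC(C)=C | intermediate
5 | [(2S,3R)-3-(2-methylprop-2-enyl)oxiran-2-yl]methanol | OC[C@@H]1O[C@@H]1CC(C)=C | intermediate
6 | (2R,3R)-3-(2-methylprop-2-enyl)oxirane-2-carbaldehyde | O=C[C@@H]1O[C@@H]1CC(C)=C | intermediate
7 | (2S,3R)-2-ethynyl-3-(2-methylprop-2-enyl)oxirane (cis) | C#C[C@@H]1O[C@@H]1CC(C)=C | intermediate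
8 | ethyl 3-methylbut-2-enoate | CCOC(=O)C=C(C)C | starting material
9 | lithium dienolate of 8 | [Li+].C=C(C)C=C([O-])OCC | intermediate
10 | tert-butyl[(1-ethoxy-3-methylbuta-1,3-dienyl)oxy]dimethylsilane | C=C(C)C=C(OCC)O[Si](C)(C)C(C)(C)C | intermediate
11 | acrolein | C=CC=O | starting material
12 | ethyl (2E,5S)-3-methyl-5-(trichlorosilyloxy)hepta-2,6-dienoate | C=C[C@@H](O[Si](Cl)(Cl)Cl)C/C(C)=C/C(=O)OCC | intermediate
13 | ethyl (2E,5S)-5-hydroxy-3-methylhepta-2,6-dienoate | C=C[C@@H](O)C/C(C)=C/C(=O)OCC | intermediate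
14 | ethyl (2E,5S)-3-methyl-5-(triethylsilyloxy)hepta-2,6-dienoate | C=C[C@@H](O[Si](CC)(CC)CC)C/C(C)=C/C(=O)OCC | intermediate
15 | (2E,5S)-3-methyl-5-(triethylsilyloxy)hepta-2,6-dien-1-ol | C=C[C@@H](O[Si](CC)(CC)CC)C/C(C)=C/CO | intermediate
16 | (2E,5S)-3-methyl-5-(triethylsilyloxy)hepta-2,6-dienal | C=C[C@@H](O[Si](CC)(CC)CC)C/C(C)=C/C=O | intermediate
17 | allenylindium iodide bearing the C8 alkoxide, indium on C13 anti to the departed C7–O bond (drawn as inner salt) | C=C(C)C[C@@H]([O-])C=C=C[In+]I | intermediate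
18 | (3S,5E,7R,8R,9R)-8-ethynyl-5,11-dimethyl-3-(triethylsilyloxy)dodeca-1,5,11-triene-7,9-diol (germacrane 2S,6R,7R,8R) | C=C[C@@H](O[Si](CC)(CC)CC)C/C(C)=C/[C@@H](O)[C@H](C#C)[C@H](O)CC(C)=C | intermediate
19 | (3S,5E,8R,9R)-8-ethynyl-9-hydroxy-5,11-dimethyl-3-(triethylsilyloxy)dodeca-1,5,11-trien-7-one | C=C[C@@H](O[Si](CC)(CC)CC)C/C(C)=C/C(=O)[C@H](C#C)[C@H](O)CC(C)=C | intermediate
20 | O8 hemiacetal of 19 with acetaldehyde (samarium-bound in the flask, drawn neutral) | C=C[C@@H](O[Si](CC)(CC)CC)C/C(C)=C/C(=O)[C@H](C#C)[C@H](OC(C)O)CC(C)=C | intermediate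
21 | (3S,5E,7R,8S,9R)-8-ethynyl-7-hydroxy-5,11-dimethyl-3-(triethylsilyloxy)dodeca-1,5,11-trien-9-yl acetate | C=C[C@@H](O[Si](CC)(CC)CC)C/C(C)=C/[C@@H](O)[C@H](C#C)[C@@H](CC(C)=C)OC(C)=O | intermediate
22 | O6-alkoxycarbonylpalladium chloride of 21 (phosphine ligands not drawn) | C=C[C@@H](O[Si](CC)(CC)CC)C/C(C)=C/[C@@H](OC(=O)[Pd]Cl)[C@H](C#C)[C@@H](CC(C)=C)OC(C)=O | intermediate
23 | lactone with a C13 alkenylpalladium chloride, Pd cis to C12 (phosphine ligands not drawn) | C=C[C@@H](O[Si](CC)(CC)CC)C/C(C)=C/[C@H]1OC(=O)/C(=C\[Pd]Cl)[C@@H]1[C@@H](CC(C)=C)OC(C)=O | intermediate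
24 | (1R)-1-[(2R,3R)-2-[(1E,4S)-2-methyl-4-(triethylsilyloxy)hexa-1,5-dienyl]-4-methylene-5-oxotetrahydrofuran-3-yl]-3-methylbut-3-enyl acetate | C=C[C@@H](O[Si](CC)(CC)CC)C/C(C)=C/[C@H]1OC(=O)C(=C)[C@@H]1[C@@H](CC(C)=C)OC(C)=O | intermediate
25 | lithium lactone enolate carrying a C13 tert-butylperoxy group | [Li+].C=C[C@@H](O[Si](CC)(CC)CC)C/C(C)=C/[C@H]1OC([O-])=C(COOC(C)(C)C)[C@@H]1[C@@H](CC(C)=C)OC(C)=O | intermediate
26 | (1R)-1-[(3R,6R,7R)-6-[(1E,4S)-2-methyl-4-(triethylsilyloxy)hexa-1,5-dienyl]-4-oxo-1,5-dioxaspiro[2.4]heptan-7-yl]-3-methylbut-3-enyl acetate | C=C[C@@H](O[Si](CC)(CC)CC)C/C(C)=C/[C@H]1OC(=O)[C@]2(CO2)[C@@H]1[C@@H](CC(C)=C)OC(C)=O | intermediate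
27 | 2-O-triethylsilyl ether of 28 | C=C[C@@H](O[Si](CC)(CC)CC)C/C(C)=C/[C@H]1OC(=O)[C@](O)(CCl)[C@@H]1[C@@H](CC(C)=C)OC(C)=O | intermediate
28 | (1R)-1-[(2R,3R,4S)-4-(chloromethyl)-4-hydroxy-2-[(1E,4S)-4-hydroxy-2-methylhexa-1,5-dienyl]-5-oxotetrahydrofuran-3-yl]-3-methylbut-3-enyl acetate | C=C[C@@H](O)C/C(C)=C/[C@H]1OC(=O)[C@](O)(CCl)[C@@H]1[C@@H](CC(C)=C)OC(C)=O | intermediate
29 | (1(10)Z,4E,2S,6R,7R,8R,11S)-8-acetoxy-13-chloro-2,11-dihydroxygermacra-1(10),4-dien-6,12-olide | CC(=O)O[C@@H]1C/C(C)=C\[C@@H](O)C/C(C)=C/[C@H]2OC(=O)[C@](O)(CCl)[C@@H]21 | target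

Total steps: 17. Longest linear sequence: 12 steps (steps 1–5 or 6–10, then 11–17).

**The three steps most likely to fail**

Step 17 (ring-closing metathesis).
- What may go wrong: intermolecular metathesis may outrun closure. The 1,1-disubstituted alkene may engage too slowly against the strain of a ten-membered ring that already holds an E alkene and a trans-fused lactone. Ruthenium hydrides may shift the allylic alcohol double bond, and Z selectivity may erode.
- Fallback: build the carbocycle before the lactone, setting out from 21. Co2(CO)8 in CH2Cl2 masks the alkyne as its dicobalt hexacarbonyl complex F1. Ring-closing metathesis of the still flexible chain gives the ten-membered dicobalt complex F2, and oxidative decomplexation with (NH4)2Ce(NO3)6 frees the cyclic alkynol F3.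
- Cyclocarbonylation as in step 14 then gives the bicyclic α-methylene lactone F4. Nucleophilic epoxidation as in step 15 gives the bicyclic spiro-epoxide F5. HCl as in step 16 leads through the bicyclic chlorohydrin silyl ether F6 back to the route at 29.

Step 11 (fragment union).
- What may go wrong: the allenyl metal may lose its axial configuration before it adds, which would scramble C7. It may be protonated instead of adding, or it may react through its propargyl form.
- Fallback: separate the two events with boron, setting out from 7. Copper-catalysed anti-SN2′ borylation (B2pin2, CuCl, Xantphos, KOt-Bu, MeOH, THF) gives the configurationally stable allenylboronate F7. After purification it adds to 16 without catalyst through a closed chair-like transition state (propargylboration), and aqueous work-up returns to the route at 18.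

Step 14 (cyclocarbonylation).
- What may go wrong: the acetyl group may migrate from O8 to O6 before carbonylation. Palladium may induce enyne cycloisomerisation, or it may ionise the allylic C6–O bond.
- Fallback: close the same bond by a radical, setting out from 21. Acylation of O6–H with PhSeC(O)Cl and pyridine gives the Se-phenyl selenocarbonate F8. Bu3SnH with Et3B/air in benzene at rt then generates the alkoxycarbonyl radical, which forms C12–C11 by 5-exo-dig cyclisation. Hydrogen transfer to the alkenyl radical returns to the route at 24.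

**Further compounds**
F1 | step 17 | dicobalt hexacarbonyl complex of the alkyne of 21 | C=C[C@@H](O[Si](CC)(CC)CC)C/C(C)=C/[C@@H](O)[C@H](C#C)[C@@H](CC(C)=C)OC(C)=O.[Co].[Co].[C-]#[O+].[C-]#[O+].[C-]#[O+].[C-]#[O+].[C-]#[O+].[C-]#[O+]
F2 | step 17 | dicobalt hexacarbonyl complex of the ten-membered alkynol F3 | CC(=O)O[C@@H]1C/C(C)=C\[C@@H](O[Si](CC)(CC)CC)C/C(C)=C/[C@@H](O)[C@@H]1C#C.[Co].[Co].[C-]#[O+].[C-]#[O+].[C-]#[O+].[C-]#[O+].[C-]#[O+].[C-]#[O+]
F3 | step 17 | (1(10)Z,4E)-cyclodecadiene with 7-ethynyl, 6-hydroxy, 8-acetoxy and 2-triethylsilyloxy groups | CC(=O)O[C@@H]1C/C(C)=C\[C@@H](O[Si](CC)(CC)CC)C/C(C)=C/[C@@H](O)[C@@H]1C#C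
F4 | step 17 | 8-acetoxy-2-(triethylsilyloxy)germacra-1(10)Z,4E,11(13)-trien-6,12-olide | CC(=O)O[C@@H]1C/C(C)=C\[C@@H](O[Si](CC)(CC)CC)C/C(C)=C/[C@H]2OC(=O)C(=C)[C@@H]21
F5 | step 17 | 11,13-epoxide of F4 (C11–O cis to H7) | CC(=O)O[C@@H]1C/C(C)=C\[C@@H](O[Si](CC)(CC)CC)C/C(C)=C/[C@H]2OC(=O)[C@]3(CO3)[C@@H]21
F6 | step 17 | 2-O-triethylsilyl ether of 29 | CC(=O)O[C@@H]1C/C(C)=C\[C@@H](O[Si](CC)(CC)CC)C/C(C)=C/[C@H]2OC(=O)[C@](O)(CCl)[C@@H]21
F7 | step 11 | (4R)-4-hydroxy-6-methylhepta-1,2,6-trienylboronic acid pinacol ester, boron anti to the departed C7–O bond | C=C(C)C[C@@H](O)C=C=CB1OC(C)(C)C(C)(C)O1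
F8 | step 14 | O6 Se-phenyl selenocarbonate of 21 | C=C[C@@H](O[Si](CC)(CC)CC)C/C(C)=C/[C@@H](OC(=O)[Se]c1ccccc1)[C@H](C#C)[C@@H](CC(C)=C)OC(C)=O
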